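It looked impossible to me that a flask charged with more D than X could end with X unreacted.

    X ⇌ Q, rate k1*(cs1 - [Q]) while solid is left; crystals form when [Q] > cs1 (cs1 = 1.3 M, k1 = 1.16 /s)
    Q + D → Q.D (k2 = 0.0483 /M/s)
    D → E (k3 = 0.0339 /s)
    L ⇌ Q.D, rate k4*(cs4 - [Q.D]) while solid is left; crystals form when [Q.D] > cs4 (cs4 = 0.70 M, k4 = 10.0 /s)

X 2.0 M; D 1.10 equiv; time 20 min

1. at 20 min, what has stopped the reaction, if anything has (for what has run out or reacted, a solid counts together with what of it has only dissolved) (forward and back rates have come level / it is still moving / all of X has reacted / D has run out first)
2. part of the X that has turned into other species by 20 min (what has only dissolved does not count)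
3. how much Q.D there is at 20 min, in percent of the X charged

- for Q.D the L are counted in
- as a solid, counted per litre of solution: X, L
- at the start none of X is in solution
- what has only dissolved of X counts as not reacted
- the reaction counts as stopped when no species that holds the X changes by six tenths of a point or more over the second half of the time
- run time (flask): 20 min

**Break-even level.** D can go two ways: to E at a rate set by D itself, or onto Q at a rate that also scales with Q. So Q is the concentration to watch. The break-even level b, here 35.1%, is the amount of Q, as a fraction of the X charged, at which D goes to Q.D and to E equally fast. With Q at a fraction q, the share of D reaching Q.D is q/(q+b).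

**Hand reckoning.** Dissolving has a time constant of 0.862 s, shorter than D's. So I held Q at solubility, 65.0% of the charge, while solid lasted. D then decays pseudo-first-order with a time constant of 0.172 min, far shorter than the run. The share is 64.9%, so at that share 1.10 equiv of D makes 71.4% of Q.D, less than the whole X charge, and the apparent excess disappears: D is the limiting reagent.

Solid lasts until Q.D reaches 35.0%, which leaves 56.1% of the X charge as D. With Q taken at 0.5 of the charge on average for that stretch, the share drops to 58.8%. I reckoned 68.0% of Q.D, with the remaining X left as Q.

**The forecast.** It said D has run out first, with 65% converted and 65% of Q.D, on the grounds that “about two-thirds of D goes to Q.D”. Its yield stood below mine.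

**The run.** The flask gave D has run out first, 65.1% converted and 65.1% of Q.D, so my figure was 2.9 percentage points high. The answer for Q.D moves by 5 points with D at 0.998 equiv or 1.21 equiv, and a shift of that size is what would put the forecast's figure out. In the neighbour flask, X is 1.2 M, under the solubility of Q, and the break-even level is 58.5%. With Q taken at 0.7 of the charge on average, the share is 54.5%, so I reckoned 59.9% of Q.D. That neighbour flask gave 57.5%, with 42% of its X still there, solid or dissolved, and 0% of its D.

Its constants belong to no real substance; the result is computed.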